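## Retrosynthetic overview
1. Jaspic acid comes from a late Cf–CH2–aryl bond made by hydroboration and B‑alkyl Suzuki coupling of an exocyclic diene. The side‑chain alkene comes from a Wittig reaction on an aldehyde, and a thiolate cleaves the aryl methyl ether and methyl ester last.
2. The diene comes from an α‑methyl enone (Saegusa dehydrogenation) made from a Wieland–Miescher‑type ketol. The trans ring fusion (Cj–H) is set by hydrogen‑atom‑transfer (HAT) hydrogenation of a Δ5 olefin.
3. The vicinal quaternary centre Ca is set by two successive deconjugative dienolate alkylations (chain first, Me last, entering from the α face). Wolff–Kishner then removes the ring ketone.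
4. The hydroxy‑enone comes from ketoreductase desymmetrization of an achiral triketone followed by aldol condensation. The cyclohexanedione ring (ring B) is present from the start, ring A forms in the aldol step (Step 3), and no other rings are made.

Atom labels used below:
- Ce = angular C–Me (Ce‑Me β).
- Cj = ring‑fusion CH.
- Ca = quaternary C bearing Me and the chain.
- Cf = CH bearing CH2Ar.
- Cb = ring ketone carbon that is later removed.

Assumptions:
- A commercial ketoreductase (KRED) from a screening panel reduces one ring C=O of triketone 3 with (S) selectivity and leaves the side‑chain methyl ketone untouched (baker's‑yeast precedent).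
- The configuration of the carbinol (Cf) in 4–6 is inconsequential, because that carbon is oxidized in Step 12.
- The thermodynamic dienolate of 7 is alkylated on the face anti to the angular methyl.

## Route

**Step 1**
Reactants: 1 (2‑methylcyclohexane‑1,3‑dione); 2 (methyl vinyl ketone)
Product: 3 (2‑methyl‑2‑(3‑oxobutyl)cyclohexane‑1,3‑dione)
Conditions: H2O, 70 °C (or cat. Et3N)
Reagents that add atoms: none
Why: Michael addition of the acidic dione C‑2 to the enone creates the achiral quaternary carbon; the product is a symmetric prochiral triketone.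

**Step 2**
Reactants: 3
Product: 4 ((2R,3S)‑3‑hydroxy‑2‑methyl‑2‑(3‑oxobutyl)cyclohexan‑1‑one)
Conditions: ketoreductase (KRED, NADPH‑dependent oxidoreductase), NADP+ (cat.), D‑glucose, glucose dehydrogenase, KPi pH 7, 10 % DMSO, 30 °C
Reagents that add atoms: none (the enzyme delivers hydride; the product gains only H)
Why: the KRED reduces one of the two enantiotopic ring carbonyls (asymmetric biocatalytic desymmetrization), setting the quaternary Ce and the carbinol in one step. The first stereocentre, Ce (S in 5), is therefore set by enzyme catalysis from an achiral substrate.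

**Step 3**
Reactants: 4
Product: 5 ((4aS,5S)‑5‑hydroxy‑4a‑methyl‑4,4a,5,6,7,8‑hexahydronaphthalen‑2(3H)‑one)
Conditions: p‑TsOH·H2O (cat.), PhH, reflux, Dean–Stark
Reagents that add atoms: none
Why: intramolecular aldol condensation (Robinson‑type ring closure) of the methyl ketone onto the remaining ring C=O forms ring A and the enone. No new stereocentre is created and Ce is untouched.

**Step 4**
Reactants: 5
Product: 6 (benzyl ether of 5)
Conditions: NaH, BnBr, TBAI (cat.), THF, 0 °C→rt
Reagents that add atoms: benzyl bromide, BrCc1ccccc1
Why: Williamson etherification masks the alcohol so that it survives the strongly basic alkylations and Wolff–Kishner reduction. Benzyl is chosen because it tolerates KOH at 200 °C and is later removed by hydrogenolysis.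

**Step 5**
Reactants: 6
Product: 7 (1‑allyl enone, conjugated; may co‑exist with its β,γ‑isomer, and both give the same dienolate)
Conditions: t‑BuOK (1.1 equiv), t‑BuOH/THF, allyl bromide, 0 °C→rt
Reagents that add atoms: allyl bromide, C=CCBr
Why: t‑BuOK generates the thermodynamic extended dienolate, which is alkylated at the α carbon (Ca) in a deconjugative alkylation. The chain is introduced first as the precursor of the CH2CH2CH=CMe2 side chain.

**Step 6**
Reactants: 7
Product: 8 (Ca quaternary, allyl β, Me α; β,γ‑enone Ci=Cj)
Conditions: t‑BuOK (2 equiv), THF, −10 °C; then MeI, −10 °C→rt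
Reagents that add atoms: iodomethane, CI
Why: the planar dienolate of 7 is methylated at Ca from the α face, anti to the axial angular methyl that shields the β face. This pushes the allyl group to the axial β position and sets Ca with the target relative configuration. The double bond moves to Ci=Cj and cannot re‑conjugate because Ca is now quaternary.

**Step 7**
Reactants: 8
Product: 9 (Cb ketone removed)
Conditions: N2H4·H2O, KOH, diethylene glycol, 130 °C then 200 °C
Reagents that add atoms: none
Why: Huang–Minlon Wolff–Kishner deoxygenation of the neopentylic ketone. The β,γ‑alkene cannot conjugate (Ca is quaternary), and the benzyl ether and terminal alkene survive.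

**Step 8**
Reactants: 9
Product: 10 (primary alcohol, Ca–CH2CH2CH2OH)
Conditions: (a) 9‑BBN, THF, 0 °C→rt; (b) NaOH, H2O2
Reagents that add atoms: hydrogen peroxide, OO (source of the hydroxyl oxygen)
Why: 9‑BBN hydroborates only the unhindered terminal alkene, not the Δ5 olefin flanked by two quaternary carbons. Anti‑Markovnikov hydroboration followed by oxidation gives the 3‑carbon chain that becomes the aldehyde for the Wittig reaction.

**Step 9**
Reactants: 10
Product: 11 (TBDPS ether)
Conditions: TBDPSCl, imidazole, DMF, rt
Reagents that add atoms: tert‑butyldiphenylchlorosilane, CC(C)(C)[Si](Cl)(c1ccccc1)c1ccccc1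
Why: silylation protects the primary alcohol against the later oxidation of the ring alcohol. TBDPS is stable to the HAT, hydrogenolysis, LDA and 9‑BBN steps.

**Step 10**
Reactants: 11
Product: 12 (Cj–H α, trans‑fused)
Conditions: Mn(dpm)3 (cat.), PhSiH3, TBHP, i‑PrOH, rt
Reagents that add atoms: none
Why: Mukaiyama–Shenvi HAT hydrogenation places H on Ci and gives a tertiary Cj radical. The β face of that radical is shielded by the axial Ce‑Me and the axial Ca chain, so the second H is delivered from the α face, giving the trans ring fusion and setting Cj.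

**Step 11**
Reactants: 12
Product: 13 (free Cf alcohol)
Conditions: H2 (1 atm), 10 % Pd/C, EtOAc/EtOH, rt
Reagents that add atoms: none
Why: hydrogenolysis of the benzyl ether. No alkenes remain at this stage, and the TBDPS ether is unaffected.

**Step 12**
Reactants: 13
Product: 14 (Cf ketone)
Conditions: Dess–Martin periodinane, NaHCO3, CH2Cl2, rt
Reagents that add atoms: none
Why: DMP oxidizes the hindered secondary alcohol. This destroys the Cf carbinol stereocentre, so its configuration is irrelevant.

**Step 13**
Reactants: 14
Product: 15 (Cg‑methyl ketone, Cg epimeric mixture, inconsequential)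
Conditions: LDA, THF, −78 °C; MeI, DMPU, −78→0 °C
Reagents that add atoms: iodomethane, CI
Why: the ketone is flanked by quaternary Ce, so only Cg can be enolized, and enolate alkylation installs the ring methyl regiospecifically.

**Step 14**
Reactants: 15
Product: 16 (α‑methyl enone, Cf=O, Cg(Me)=Ch)
Conditions: LDA, TMSCl, THF, −78 °C; then Pd(OAc)2, MeCN, rt
Reagents that add atoms: none (TMS is lost)
Why: Saegusa–Ito oxidation of the silyl enol ether by β‑hydride elimination gives the endocyclic conjugated enone that fixes the Cg=Ch alkene position.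

**Step 15**
Reactants: 16
Product: 17 (Cf exocyclic methylene, conjugated with Cg=Ch)
Conditions: Cp2TiMe2, toluene/THF, 75 °C, dark
Reagents that add atoms: dimethyltitanocene, C[Ti](C)(C1C=CC=C1)C1C=CC=C1 (delivers the =CH2 carbon)
Why: Petasis methylenation converts the hindered, non‑enolizable‑side conjugated ketone to the diene without touching the silyl ether.

**Step 16**
Reactants: 17; 18 (methyl 3‑bromo‑4‑methoxybenzoate)
Product: 19 (aryl‑coupled product, Cf–CH2Ar)
Conditions: (a) 9‑BBN, THF, rt; (b) 18, Pd(dppf)Cl2, K3PO4 (aq), THF/DMF, 65 °C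
Reagents that add atoms: none (the aryl group comes from 18; boron is lost)
Why: 9‑BBN hydroborates the accessible exocyclic methylene, not the trisubstituted ring alkene. Syn addition of H from the α face, anti to the axial Ce‑Me, sets Cf‑H α and leaves CH2B equatorial (β). B‑alkyl Suzuki–Miyaura coupling then retains that configuration.

**Step 17**
Reactants: 19
Product: 20 (primary alcohol)
Conditions: TBAF, THF, rt
Reagents that add atoms: none
Why: fluoride removes the silyl ether; the methyl ester, aryl methyl ether and alkene are stable.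

**Step 18**
Reactants: 20
Product: 21 (aldehyde)
Conditions: Dess–Martin periodinane, NaHCO3, CH2Cl2, rt
Reagents that add atoms: none
Why: mild oxidation of the primary alcohol leaves the alkene and ester intact.

**Step 19**
Reactants: 21
Product: 22 (Ca–CH2CH2CH=CMe2 installed; methyl ester and aryl methyl ether still in place)
Conditions: i‑PrPPh3I, KOt‑Bu, THF, 0 °C→rt
Reagents that add atoms: isopropyltriphenylphosphonium iodide, CC(C)[P+](c1ccccc1)(c1ccccc1)c1ccccc1.[I-] (supplies the CMe2 unit)
Why: Wittig olefination of the aldehyde with isopropylidene ylide builds the 4‑methylpent‑3‑enyl chain. The ylide does not attack the ester, and no stereocentre is involved.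

**Step 20**
Reactants: 22
Product: 23 (jaspic acid)
Conditions: NaSEt, DMF, 120 °C; then 1 M HCl
Reagents that add atoms: none (the methyl groups leave as EtSMe)
Why: thiolate SN2 demethylation cleaves both the electron‑poor aryl methyl ether (para to the ester) and the methyl ester, giving the 4‑hydroxybenzoic acid without touching the alkenes or any stereocentre.

## Compound list
1 | 2‑methylcyclohexane‑1,3‑dione | CC1C(=O)CCCC1=O | starting material
2 | methyl vinyl ketone | C=CC(C)=O | starting material
3 | 2‑methyl‑2‑(3‑oxobutyl)cyclohexane‑1,3‑dione | CC(=O)CCC1(C)C(=O)CCCC1=O | intermediate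
4 | (2R,3S)‑3‑hydroxy‑2‑methyl‑2‑(3‑oxobutyl)cyclohexan‑1‑one | CC(=O)CC[C@@]1(C)C(=O)CCC[C@@H]1O | intermediate
5 | (4aS,5S)‑5‑hydroxy‑4a‑methyl‑hexahydronaphthalen‑2(3H)‑one | O=C1C=C2CCC[C@H](O)[C@@]2(C)CC1 | intermediate
6 | benzyl ether of 5 | O=C1C=C2CCC[C@H](OCc3ccccc3)[C@@]2(C)CC1 | intermediate
7 | 1‑allyl‑Δ1(8a) enone | C=CCC1=C2CCC[C@H](OCc3ccccc3)[C@@]2(C)CCC1=O | intermediate
8 | 1‑allyl(β)‑1‑methyl(α) β,γ‑enone | C=CC[C@@]1(C)C(=O)CC[C@]2(C)[C@@H](OCc3ccccc3)CCC=C12 | intermediate
9 | deoxygenated Δ5 olefin | C=CC[C@@]1(C)CCC[C@]2(C)[C@@H](OCc3ccccc3)CCC=C12 | intermediate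
10 | primary alcohol | OCCC[C@@]1(C)CCC[C@]2(C)[C@@H](OCc3ccccc3)CCC=C12 | intermediate
11 | TBDPS ether | CC(C)(C)[Si](c1ccccc1)(c1ccccc1)OCCC[C@@]1(C)CCC[C@]2(C)[C@@H](OCc3ccccc3)CCC=C12 | intermediate
12 | trans‑decalin (Cj–H α) | CC(C)(C)[Si](c1ccccc1)(c1ccccc1)OCCC[C@@]1(C)CCC[C@]2(C)[C@@H](OCc3ccccc3)CCC[C@@H]12 | intermediate
13 | free ring alcohol | CC(C)(C)[Si](c1ccccc1)(c1ccccc1)OCCC[C@@]1(C)CCC[C@]2(C)[C@@H](O)CCC[C@@H]12 | intermediate
14 | ring ketone | CC(C)(C)[Si](c1ccccc1)(c1ccccc1)OCCC[C@@]1(C)CCC[C@]2(C)C(=O)CCC[C@@H]12 | intermediate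
15 | α‑methyl ketone (Cg epimeric mixture) | CC(C)(C)[Si](c1ccccc1)(c1ccccc1)OCCC[C@@]1(C)CCC[C@]2(C)C(=O)C(C)CC[C@@H]12 | intermediate
16 | α‑methyl enone | CC(C)(C)[Si](c1ccccc1)(c1ccccc1)OCCC[C@@]1(C)CCC[C@]2(C)C(=O)C(C)=CC[C@@H]12 | intermediate
17 | exocyclic diene | CC(C)(C)[Si](c1ccccc1)(c1ccccc1)OCCC[C@@]1(C)CCC[C@]2(C)C(=C)C(C)=CC[C@@H]12 | intermediate
18 | methyl 3‑bromo‑4‑methoxybenzoate | COC(=O)c1ccc(OC)c(Br)c1 | starting material
19 | coupled aryl compound | CC(C)(C)[Si](c1ccccc1)(c1ccccc1)OCCC[C@@]1(C)CCC[C@]2(C)[C@@H](Cc3cc(C(=O)OC)ccc3OC)C(C)=CC[C@@H]12 | intermediate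
20 | primary alcohol | OCCC[C@@]1(C)CCC[C@]2(C)[C@@H](Cc3cc(C(=O)OC)ccc3OC)C(C)=CC[C@@H]12 | intermediate
21 | aldehyde | O=CCC[C@@]1(C)CCC[C@]2(C)[C@@H](Cc3cc(C(=O)OC)ccc3OC)C(C)=CC[C@@H]12 | intermediate
22 | methyl ester / aryl methyl ether of target | CC(C)=CCC[C@@]1(C)CCC[C@]2(C)[C@@H](Cc3cc(C(=O)OC)ccc3OC)C(C)=CC[C@@H]12 | intermediate
23 | jaspic acid | CC(C)=CCC[C@@]1(C)CCC[C@]2(C)[C@@H](Cc3cc(C(=O)O)ccc3O)C(C)=CC[C@@H]12 | target

## Totals
Total steps: 20. Longest linear sequence: 20 steps (compound 18 joins convergently at Step 16).

## Three steps most likely to fail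
1. **Step 6 (facial selectivity of the second alkylation, setting Ca).** The α:β ratio may be modest because the target has the axial chain 1,3‑diaxial to the angular methyl.
2. **Step 10 (hindered Δ5 olefin reduction).** HAT hydrogenation may be slow or may give a cis‑fused epimer.
   Fallback: hydroborate from the α face (BH3·SMe2), which gives syn H at Cj and B at Ci. Oxidize to the C‑6 alcohol, then remove it by Barton–McCombie deoxygenation.
3. **Step 16 (B‑alkyl Suzuki of a β‑branched neopentyl‑type borane with an ortho‑substituted aryl bromide).** Protodeboronation or β‑hydride elimination could compete with coupling.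
   Fallback: hydroborate/oxidize to the primary alcohol, convert it to the iodide (Appel), and join it to 18 by Ni‑catalysed cross‑electrophile coupling (or Negishi coupling of an arylzinc) instead of the boron route.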